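**Falling constant.** A first-order constant of 0.0143 s⁻¹ fits the first 25.0 s of beta, the flask asked about, yet from 60.0 s to 90.0 s beta gives 0.0101 s⁻¹, which is less. By 90.0 s beta has lost 0.0330 M of substrate, far more than its acid charge, so acid is taken as unconsumed and the pH as staying at that of the charge.

| flask | substrate | acid | remark | time |
|---|---|---|---|---|
| beta | 0.050 M | 1.5 mM | the very flask that is asked about, followed so far |  |
| epsilon | 0.034 M | 1.5 mM | run made earlier |  |
| flask | 0.050 M | 1.50 mM |  | 3.0 min |

| run | time / s | substrate / % | target / % |
|---|---|---|---|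
| beta | 10.0 | 87 | 8 |
| beta | 25.0 | 70 | 15 |
| beta | 40.0 | 59 | 24 |
| beta | 60.0 | 46 | 30 |
| beta | 90.0 | 34 | 38 |
| epsilon | 10.0 | 89 | 8 |
| epsilon | 20.0 | 79 | 12 |
| epsilon | 40.0 | 62 | 23 |
| epsilon | 80.0 | 41 | 42 |

(standard deviation of a reading: 1.5 percentage points)

- part of the substrate that has reacted at 3.0 min
- pH of the solution at 3.0 min

- acid is the free proton; pH is minus the decimal logarithm of its molar concentration

**Clearing it.** Each value is a local first-order constant belonging to a mean substrate level, 0.0418 M and 0.0198 M. A straight line through both reaches, at zero substrate, the floor constant 0.00632 s⁻¹, a pseudo-first-order constant at this acid charge, read from scattered readings. Epsilon tests this line: at its mean level the line gives 0.0121 s⁻¹, and its first 20.0 s read 0.0118 s⁻¹.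

**Going round.** From 90.0 s to 3.0 min in beta, the constant at the last reading leaves 14.4 % of the substrate. Putting that answer back, with the mean level of the stretch, leaves 15.9 %, so this reckoning gives 84.1 % reacted.

**Forecast.** The forecast gives 84.5 % (81 % to 88 %) and pH 2.83 (2.79 to 3.03), saying of the acid: “It looks like a catalyst”.

**Result.** Beta reaches 85.8 % reacted at pH 2.82.

    substrate + acid → weak acid + acid + target (k = 260 L mol⁻¹ min⁻¹)
    weak acid ⇌ conjugate base + acid, settled at all times (K = 6.30 × 10⁻⁹ M)
    substrate → weak acid + target (k = 0.0630 min⁻¹)
    2 substrate → homo dimer (k = 4.90 L mol⁻¹ min⁻¹)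

At 3.00 min in beta, homo dimer, which takes two substrate at each turn, holds 31.2 % of the substrate charged. The floor serves again for beta read at 50 s: the starting constant leaves 45.3 %, and one more round leaves 53.0 %. The simulated flask holds 51.2 % of its substrate then.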